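Here is my number for your flask.

free monomer 0.50 M; protic impurity 0.500 M; pre-initiator 2.5 mM; time 3.0 h

    pre-initiator → initiator (k1 = 0.0105 min⁻¹)
    free monomer + initiator → living end + monomer in chains (k2 = 0.101 M⁻¹ min⁻¹)
    protic impurity + free monomer → quenched substrate (k3 = 0.300 M⁻¹ min⁻¹)
    free monomer + living end → monomer in chains + living end, rate k4*[living end]*[free monomer] (k4 = 50.2 M⁻¹ min⁻¹)
    initiator → spent initiator (k5 = 0.128 min⁻¹)

* average number of monomer units in a chain (chains begun, living or dead) at 3.0 h
* part of the free monomer that has reacted at 3.0 h

You can reckon this without following time. Each living end adds monomer at k4[free monomer], while ln[protic impurity] falls at k3[free monomer]. Divide one by the other and both [free monomer] and time cancel. What remains is a selectivity factor, k4/k3 = 167, the number of units a living end adds for each unit fall in ln[protic impurity].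

Next you need the size of that fall. Protic impurity and free monomer are charged equally and are consumed one for one, so I treat the quench as running alone, which gives a fall of 3.33 by 3.0 h. A chain present from the start would then reach 556 units. Chains begin along the way, though. The same division gives their count a slope of (k2/k3)[initiator] on this scale. If I assume a steady [initiator], chains begin evenly along that fall, so my number is 279, half of the figure for a chain present from the start. The quench alone would consume 96.4% of the free monomer.

Your forecast of 230 is lower than my chain length, and its 98.8% is higher than my conversion. Your grounds include that “the initiator is mostly lost to its own decay”.

The simulation gives 227 and 98.7%, both within your forecast's margins. In this flask at 0.0991 h, free monomer has a half-life of 0.15 h against protic impurity, far shorter than 49 d against initiator. By 3.00 h, quenched substrate holds 94.2% of the free monomer charged and chains hold 4.50%. With 5.76% of the protic impurity's charge left, half of 167 times the fall gives 238. The same flask read at 2.0 h, with 6.88% left, gives 223 by this rule and 203 in its run.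

All constants stand for no real mixture; the result is computed.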